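## Retrosynthetic overview

1. The target (2S)-flavanone 20 comes from its bis-MOM ether 19, which is obtained from racemate 18 by kinetic resolution (asymmetric transfer hydrogenation consumes the 2R enantiomer).
2. Ring C is the only ring built. It closes by oxa-Michael addition of the single free phenol of 2'-hydroxychalcone 17; rings A and B are bought as benzenoid starting materials.
3. The key C–C bond (Cα–Cβ of chalcone 17) is made by Claisen–Schmidt aldol condensation of ring A acetophenone 15 with ring B aldehyde 8.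
4. Acetophenone 15 comes from 2',6'-dihydroxy-4'-methoxyacetophenone by mono-MOM protection, O-prenylation and para-Claisen rearrangement. This places prenyl between OMe and OMOM and leaves the free OH next to the ring hydrogen, which fixes the 6-prenyl regiochemistry.
5. Aldehyde 8 comes from 2-bromoisovanillin by acetal and MOM protection, Br–Li exchange, and coupling of the arylcopper with geranyl bromide.

Assumption: 2-bromoisovanillin (1) and 2',6'-dihydroxy-4'-methoxyacetophenone (9) are bought as catalogue chemicals.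

## Route

Step 1
Reactants: 1 2-bromo-3-hydroxy-4-methoxybenzaldehyde
Product: 2 2-bromo-3-(1,3-dioxolan-2-yl)-6-methoxyphenol
Conditions: HOCH2CH2OH (3 equiv), p-TsOH·H2O (5 mol %), toluene, Dean–Stark reflux
Reagents that add atoms: ethylene glycol, OCCO
Why: Acid-catalysed acetalisation with azeotropic water removal masks the aldehyde before the organolithium step, and is run before any MOM ether is present so that no MOM group is exposed to TsOH.

Step 2
Reactants: 2 2-bromo-3-(1,3-dioxolan-2-yl)-6-methoxyphenol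
Product: 3 2-[2-bromo-4-methoxy-3-(methoxymethoxy)phenyl]-1,3-dioxolane
Conditions: MOMCl (1.5 equiv), iPr2NEt (2 equiv), CH2Cl2, 0 °C to rt
Reagents that add atoms: chloromethyl methyl ether (MOMCl), COCCl
Why: O-alkylation of the acidic ortho-bromophenol gives a MOM ether that is inert to n-BuLi and to the later basic steps, while the acetal is untouched by the amine-buffered medium.

Step 3
Reactants: 3 2-[2-bromo-4-methoxy-3-(methoxymethoxy)phenyl]-1,3-dioxolane; 4 geranyl bromide [(2E)-1-bromo-3,7-dimethylocta-2,6-diene]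
Product: 7 2-{2-[(2E)-3,7-dimethylocta-2,6-dien-1-yl]-4-methoxy-3-(methoxymethoxy)phenyl}-1,3-dioxolane, via aryllithium 5 (not isolated), via arylcopper 6 (not isolated)
Conditions: n-BuLi (1.05 equiv), THF, −78 °C, 30 min; CuBr·SMe2 (1.1 equiv), −78 to −40 °C; 4 (1.3 equiv), −78 °C to rt
Reagents that add atoms: none
Why: Bromine–lithium exchange gives an aryllithium chelated by the flanking OMOM and dioxolane oxygens, and after transmetalation the arylcopper alkylates geranyl bromide at the primary carbon (SN2 allylic substitution) with the E double bond retained.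

Step 4
Reactants: 7 geranylated aryl dioxolane
Product: 8 2-[(2E)-3,7-dimethylocta-2,6-dien-1-yl]-4-methoxy-3-(methoxymethoxy)benzaldehyde
Conditions: HCl (0.5 M aq.)/THF (1:4), rt, 1 h
Reagents that add atoms: water, O
Why: Acetal hydrolysis is fast because the para-methoxy group stabilises the oxocarbenium ion, so dilute acid at rt suffices and the aryl MOM ether and the geranyl chain survive.

Step 5
Reactants: 9 1-(2,6-dihydroxy-4-methoxyphenyl)ethanone
Product: 10 1-[2-hydroxy-4-methoxy-6-(methoxymethoxy)phenyl]ethanone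
Conditions: MOMCl (1.1 equiv), iPr2NEt (1.5 equiv), CH2Cl2, 0 °C to rt
Reagents that add atoms: chloromethyl methyl ether (MOMCl), COCCl
Why: Mono-etherification of the symmetric diol stops cleanly because the remaining OH is then locked in a strong hydrogen bond to the carbonyl and is much less nucleophilic.

Step 6
Reactants: 10 1-[2-hydroxy-4-methoxy-6-(methoxymethoxy)phenyl]ethanone; 11 prenyl bromide (1-bromo-3-methylbut-2-ene)
Product: 12 1-[4-methoxy-2-(methoxymethoxy)-6-(3-methylbut-2-en-1-yloxy)phenyl]ethanone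
Conditions: K2CO3 (2 equiv), 11 (1.5 equiv), DMF, 40 °C
Reagents that add atoms: none
Why: Williamson etherification of the phenoxide with a reactive primary allylic bromide in a dipolar aprotic solvent gives the O-prenyl ether.

Step 7
Reactants: 12 1-[4-methoxy-2-(methoxymethoxy)-6-(3-methylbut-2-en-1-yloxy)phenyl]ethanone
Product: 15 1-[6-hydroxy-4-methoxy-2-(methoxymethoxy)-3-(3-methylbut-2-en-1-yl)phenyl]ethanone, via ortho-dienone 13 (not isolated), via para-dienone 14 (not isolated)
Conditions: PhNEt2, 200 °C (sealed tube), 3 h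
Reagents that add atoms: none
Why: Aromatic Claisen rearrangement to the free ortho carbon gives a crowded 1,1-dimethylallyl dienone that undergoes a Cope shift to the para carbon (para-Claisen rearrangement), which lies between OMe and OMOM, and tautomerisation returns a phenol that now sits next to the ring hydrogen.

Step 8
Reactants: 15 1-[6-hydroxy-4-methoxy-2-(methoxymethoxy)-3-(3-methylbut-2-en-1-yl)phenyl]ethanone; 8 2-[(2E)-3,7-dimethylocta-2,6-dien-1-yl]-4-methoxy-3-(methoxymethoxy)benzaldehyde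
Product: 17 (2E)-3-{2-[(2E)-3,7-dimethylocta-2,6-dien-1-yl]-4-methoxy-3-(methoxymethoxy)phenyl}-1-[6-hydroxy-4-methoxy-2-(methoxymethoxy)-3-(3-methylbut-2-en-1-yl)phenyl]prop-2-en-1-one, via aldol adduct 16 (not isolated)
Conditions: KOH (50% aq., 10 equiv), EtOH, rt, 48 h
Reagents that add atoms: none
Why: Claisen–Schmidt (crossed aldol) condensation of the methyl ketone enolate with the non-enolisable aldehyde, followed by E1cB loss of water, gives the E-enone, and MOM ethers and both terpenoid chains are inert to hydroxide.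

Step 9
Reactants: 17 2'-hydroxychalcone
Product: 18 rac-2-{2-[(2E)-3,7-dimethylocta-2,6-dien-1-yl]-4-methoxy-3-(methoxymethoxy)phenyl}-7-methoxy-5-(methoxymethoxy)-6-(3-methylbut-2-en-1-yl)-2,3-dihydro-4H-chromen-4-one
Conditions: NaOAc (10 equiv), EtOH, reflux, 24 h
Reagents that add atoms: none
Why: Intramolecular oxa-Michael addition (6-endo-trig) of the only free phenol closes ring C with O1 on the side bearing the ring hydrogen, which places prenyl at C6, and the 6'-OMOM group twists the enone so the equilibrium favours the flavanone, formed as the racemate at C2.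

Step 10
Reactants: 18 racemic bis-MOM flavanone
Product: 19 (2S)-2-{2-[(2E)-3,7-dimethylocta-2,6-dien-1-yl]-4-methoxy-3-(methoxymethoxy)phenyl}-7-methoxy-5-(methoxymethoxy)-6-(3-methylbut-2-en-1-yl)-2,3-dihydro-4H-chromen-4-one
Conditions: RuCl[(R,R)-TsDPEN](p-cymene) (2 mol %), HCO2H/Et3N (5:2), EtOAc, 30 °C, stopped at ca. 52–55% conversion; chromatography
Reagents that add atoms: none
Why: In this Noyori-type asymmetric transfer hydrogenation with kinetic resolution the (R,R)-catalyst forms the 4R carbinol and does so rapidly only with the 2R ketone (axial hydride delivery to the cis-(2R,4R)-flavan-4-ol), so the 2S ketone is recovered in high ee and is separated from the more polar alcohol, the isolated trisubstituted alkenes being inert to the ruthenium hydride.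

Step 11
Reactants: 19 (2S) bis-MOM flavanone
Product: 20 (2S)-5-hydroxy-2-{3-hydroxy-4-methoxy-2-[(2E)-3,7-dimethylocta-2,6-dien-1-yl]phenyl}-7-methoxy-6-(3-methylbut-2-en-1-yl)-2,3-dihydro-4H-chromen-4-one
Conditions: HCl (3 M aq.)/MeOH (1:5), 40 °C, 2–3 h, HPLC control
Reagents that add atoms: none
Why: Acid-catalysed acetal methanolysis removes both MOM ethers, and the C2 stereocentre is not touched because racemisation of flavanones runs through base-induced ring opening, while the low temperature keeps the prenyl and geranyl groups from cyclising onto the neighbouring phenols.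

## Compound list

1 | 2-bromo-3-hydroxy-4-methoxybenzaldehyde (2-bromoisovanillin) | COc1ccc(C=O)c(Br)c1O | starting material
2 | 2-bromo-3-(1,3-dioxolan-2-yl)-6-methoxyphenol | COc1ccc(C2OCCO2)c(Br)c1O | intermediate
3 | 2-[2-bromo-4-methoxy-3-(methoxymethoxy)phenyl]-1,3-dioxolane | COCOc1c(Br)c(C2OCCO2)ccc1OC | intermediate
4 | geranyl bromide, (2E)-1-bromo-3,7-dimethylocta-2,6-diene | BrC/C=C(\C)CCC=C(C)C | starting material
5 | [2-(1,3-dioxolan-2-yl)-5-methoxy-6-(methoxymethoxy)phenyl]lithium | COCOc1c([Li])c(C2OCCO2)ccc1OC | intermediate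
6 | [2-(1,3-dioxolan-2-yl)-5-methoxy-6-(methoxymethoxy)phenyl]copper | COCOc1c([Cu])c(C2OCCO2)ccc1OC | intermediate
7 | 2-{2-[(2E)-3,7-dimethylocta-2,6-dien-1-yl]-4-methoxy-3-(methoxymethoxy)phenyl}-1,3-dioxolane | COCOc1c(C/C=C(\C)CCC=C(C)C)c(C2OCCO2)ccc1OC | intermediate
8 | 2-[(2E)-3,7-dimethylocta-2,6-dien-1-yl]-4-methoxy-3-(methoxymethoxy)benzaldehyde | COCOc1c(C/C=C(\C)CCC=C(C)C)c(C=O)ccc1OC | intermediate
9 | 1-(2,6-dihydroxy-4-methoxyphenyl)ethanone | CC(=O)c1c(O)cc(OC)cc1O | starting material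
10 | 1-[2-hydroxy-4-methoxy-6-(methoxymethoxy)phenyl]ethanone | CC(=O)c1c(O)cc(OC)cc1OCOC | intermediate
11 | prenyl bromide, 1-bromo-3-methylbut-2-ene | CC(C)=CCBr | starting material
12 | 1-[4-methoxy-2-(methoxymethoxy)-6-(3-methylbut-2-en-1-yloxy)phenyl]ethanone | CC(=O)c1c(OCC=C(C)C)cc(OC)cc1OCOC | intermediate
13 | 2-acetyl-5-methoxy-3-(methoxymethoxy)-6-(2-methylbut-3-en-2-yl)cyclohexa-2,4-dien-1-one (ortho-dienone) | CC(=O)C1=C(OCOC)C=C(OC)C(C(C)(C)C=C)C1=O | intermediate
14 | 2-acetyl-5-methoxy-3-(methoxymethoxy)-4-(3-methylbut-2-en-1-yl)cyclohexa-2,5-dien-1-one (para-dienone) | CC(=O)C1=C(OCOC)C(CC=C(C)C)C(OC)=CC1=O | intermediate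
15 | 1-[6-hydroxy-4-methoxy-2-(methoxymethoxy)-3-(3-methylbut-2-en-1-yl)phenyl]ethanone | CC(=O)c1c(O)cc(OC)c(CC=C(C)C)c1OCOC | intermediate
16 | rac-3-{2-[(2E)-3,7-dimethylocta-2,6-dien-1-yl]-4-methoxy-3-(methoxymethoxy)phenyl}-3-hydroxy-1-[6-hydroxy-4-methoxy-2-(methoxymethoxy)-3-(3-methylbut-2-en-1-yl)phenyl]propan-1-one | COCOc1c(CC=C(C)C)c(OC)cc(O)c1C(=O)CC(O)c1ccc(OC)c(OCOC)c1C/C=C(\C)CCC=C(C)C | intermediate
17 | (2E)-3-{2-[(2E)-3,7-dimethylocta-2,6-dien-1-yl]-4-methoxy-3-(methoxymethoxy)phenyl}-1-[6-hydroxy-4-methoxy-2-(methoxymethoxy)-3-(3-methylbut-2-en-1-yl)phenyl]prop-2-en-1-one | COCOc1c(CC=C(C)C)c(OC)cc(O)c1C(=O)/C=C/c1ccc(OC)c(OCOC)c1C/C=C(\C)CCC=C(C)C | intermediate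
18 | rac-2-{2-[(2E)-3,7-dimethylocta-2,6-dien-1-yl]-4-methoxy-3-(methoxymethoxy)phenyl}-7-methoxy-5-(methoxymethoxy)-6-(3-methylbut-2-en-1-yl)-2,3-dihydro-4H-chromen-4-one | COc1ccc(C2CC(=O)c3c(cc(OC)c(CC=C(C)C)c3OCOC)O2)c(C/C=C(\C)CCC=C(C)C)c1OCOC | intermediate
19 | (2S)-2-{2-[(2E)-3,7-dimethylocta-2,6-dien-1-yl]-4-methoxy-3-(methoxymethoxy)phenyl}-7-methoxy-5-(methoxymethoxy)-6-(3-methylbut-2-en-1-yl)-2,3-dihydro-4H-chromen-4-one | COc1ccc([C@@H]2CC(=O)c3c(cc(OC)c(CC=C(C)C)c3OCOC)O2)c(C/C=C(\C)CCC=C(C)C)c1OCOC | intermediate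
20 | (2S)-5-hydroxy-2-{3-hydroxy-4-methoxy-2-[(2E)-3,7-dimethylocta-2,6-dien-1-yl]phenyl}-7-methoxy-6-(3-methylbut-2-en-1-yl)-2,3-dihydro-4H-chromen-4-one | COc1ccc([C@@H]2CC(=O)c3c(cc(OC)c(CC=C(C)C)c3O)O2)c(C/C=C(\C)CCC=C(C)C)c1O | target

## Step count and risks

Total step count: 11. Longest linear sequence: 8 steps (1 → 2 → 3 → 7 → 8 → 17 → 18 → 19 → 20).

**Step 7 (para-Claisen at 200 °C).** It may give the ortho product, lose the prenyl group or lose MOM. The fallback sets out from 9 and comes back at 15, and places the prenyl group by an ortho-Claisen rearrangement whose regiochemistry cannot vary. Monosilylation of 9 (TBSCl, imidazole, DMF) gives 1-[2-(tert-butyldimethylsilyloxy)-6-hydroxy-4-methoxyphenyl]ethanone F1. Tsuji–Trost O-allylation with isobutyl 2-methylbut-3-en-2-yl carbonate and Pd(PPh3)4 in THF at 0 °C gives the tertiary ether 1-[2-(tert-butyldimethylsilyloxy)-4-methoxy-6-(2-methylbut-3-en-2-yloxy)phenyl]ethanone F2. Heating in toluene at 110 °C moves the allyl unit to the only free ortho carbon as a normal prenyl group, giving 1-[6-(tert-butyldimethylsilyloxy)-2-hydroxy-4-methoxy-3-(3-methylbut-2-en-1-yl)phenyl]ethanone F3. NaH and MOMCl in DMF cap the phenol next to the prenyl group to give 1-[6-(tert-butyldimethylsilyloxy)-4-methoxy-2-(methoxymethoxy)-3-(3-methylbut-2-en-1-yl)phenyl]ethanone F4, and TBAF buffered with AcOH removes the silyl group to give 15.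

**Step 10 (kinetic resolution).** The peri 5-OMOM group and the ortho-geranyl aryl group may slow the reduction or lower the selectivity factor. The fallback sets out from 18 and comes back at 19 by physical separation: preparative HPLC or SFC on an amylose tris(3,5-dimethylphenylcarbamate) phase gives 19 directly. The 2R enantiomer is racemised by NaOAc in hot EtOH (ring opening to 17 and reclosure) and recycled. This fallback makes no new compound (F0).

**Step 11 (global MOM removal).** The hindered 3'-OMOM group needs real acid, which risks chroman formation from the ortho-prenyl and ortho-geranyl phenols and erosion of ee. The fallback sets out from 8 and comes back at 20, and changes the protecting-group plan so that only the labile peri MOM is left for the end. The MOM ether of 8 is cleaved at the fragment stage (2 M HCl, MeOH/THF, rt) to give 2-[(2E)-3,7-dimethylocta-2,6-dien-1-yl]-3-hydroxy-4-methoxybenzaldehyde F5. Claisen–Schmidt condensation of F5 with 15 (excess KOH, EtOH) gives (2E)-3-{2-[(2E)-3,7-dimethylocta-2,6-dien-1-yl]-3-hydroxy-4-methoxyphenyl}-1-[6-hydroxy-4-methoxy-2-(methoxymethoxy)-3-(3-methylbut-2-en-1-yl)phenyl]prop-2-en-1-one F6. NaOAc in refluxing EtOH closes it to rac-2-{2-[(2E)-3,7-dimethylocta-2,6-dien-1-yl]-3-hydroxy-4-methoxyphenyl}-7-methoxy-5-(methoxymethoxy)-6-(3-methylbut-2-en-1-yl)-2,3-dihydro-4H-chromen-4-one F7. The same transfer-hydrogenation resolution leaves (2S)-2-{2-[(2E)-3,7-dimethylocta-2,6-dien-1-yl]-3-hydroxy-4-methoxyphenyl}-7-methoxy-5-(methoxymethoxy)-6-(3-methylbut-2-en-1-yl)-2,3-dihydro-4H-chromen-4-one F8. Its carbonyl-activated 5-OMOM group is removed with 0.5 M HCl in MeOH at rt to give 20.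

## Further compounds

F1 | step 7 | 1-[2-(tert-butyldimethylsilyloxy)-6-hydroxy-4-methoxyphenyl]ethanone | CC(=O)c1c(O)cc(OC)cc1O[Si](C)(C)C(C)(C)C
F2 | step 7 | 1-[2-(tert-butyldimethylsilyloxy)-4-methoxy-6-(2-methylbut-3-en-2-yloxy)phenyl]ethanone | CC(=O)c1c(OC(C)(C)C=C)cc(OC)cc1O[Si](C)(C)C(C)(C)C
F3 | step 7 | 1-[6-(tert-butyldimethylsilyloxy)-2-hydroxy-4-methoxy-3-(3-methylbut-2-en-1-yl)phenyl]ethanone | CC(=O)c1c(O)c(CC=C(C)C)c(OC)cc1O[Si](C)(C)C(C)(C)C
F4 | step 7 | 1-[6-(tert-butyldimethylsilyloxy)-4-methoxy-2-(methoxymethoxy)-3-(3-methylbut-2-en-1-yl)phenyl]ethanone | CC(=O)c1c(OCOC)c(CC=C(C)C)c(OC)cc1O[Si](C)(C)C(C)(C)C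
F0 | step 10 | none | none
F5 | step 11 | 2-[(2E)-3,7-dimethylocta-2,6-dien-1-yl]-3-hydroxy-4-methoxybenzaldehyde | COc1ccc(C=O)c(C/C=C(\C)CCC=C(C)C)c1O
F6 | step 11 | (2E)-3-{2-[(2E)-3,7-dimethylocta-2,6-dien-1-yl]-3-hydroxy-4-methoxyphenyl}-1-[6-hydroxy-4-methoxy-2-(methoxymethoxy)-3-(3-methylbut-2-en-1-yl)phenyl]prop-2-en-1-one | COCOc1c(CC=C(C)C)c(OC)cc(O)c1C(=O)/C=C/c1ccc(OC)c(O)c1C/C=C(\C)CCC=C(C)C
F7 | step 11 | rac-2-{2-[(2E)-3,7-dimethylocta-2,6-dien-1-yl]-3-hydroxy-4-methoxyphenyl}-7-methoxy-5-(methoxymethoxy)-6-(3-methylbut-2-en-1-yl)-2,3-dihydro-4H-chromen-4-one | COc1ccc(C2CC(=O)c3c(cc(OC)c(CC=C(C)C)c3OCOC)O2)c(C/C=C(\C)CCC=C(C)C)c1O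
F8 | step 11 | (2S)-2-{2-[(2E)-3,7-dimethylocta-2,6-dien-1-yl]-3-hydroxy-4-methoxyphenyl}-7-methoxy-5-(methoxymethoxy)-6-(3-methylbut-2-en-1-yl)-2,3-dihydro-4H-chromen-4-one | COc1ccc([C@@H]2CC(=O)c3c(cc(OC)c(CC=C(C)C)c3OCOC)O2)c(C/C=C(\C)CCC=C(C)C)c1O
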